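All runs are calculated with made-up constants, noise included.

Target forms when starting material meets partner, and I take that as one for one. Beta stands still at 67.7 % of target beside 31.6 % of starting material, so I read partner as the limiting reagent.

| flask | starting material | partner | second substrate | third substrate | temperature | remark | time |
|---|---|---|---|---|---|---|---|
| beta | 0.25 M | 1.1 equiv | 0.20 equiv | 0.20 equiv (fed, over 3.0 h) | 10 °C | run made earlier; the fed solution adds 0.25 times the starting volume |  |
| delta | 0.25 M | 1.8 equiv | 0.20 equiv | 0.20 equiv (fed, over 3.0 h) | 25 °C | run made earlier; the fed solution adds 0.25 times the starting volume |  |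
| gamma | 0.25 M | 0.80 equiv | 0.29 equiv | 0.20 equiv (fed, over 3.0 h) | 10 °C | run made earlier; the fed solution adds 0.25 times the starting volume |  |
| east | 0.25 M | 1.20 equiv | 0.800 equiv | 0.200 equiv | 25 °C | everything together at the start, the whole solution of third substrate included, so that from the start the volume is larger by 0.25 times the starting volume | 12 h |
| north-east | 0.25 M | 0.800 equiv | 0.200 equiv | 0.200 equiv (fed, over 3.0 h) | 25 °C | the fed solution adds 0.25 times the starting volume | 12 h |

| run | time / h | target / % | starting material / % |
|---|---|---|---|
| beta | 2.00 | 52.9 | 45.8 |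
| beta | 3.00 | 58.2 | 41.2 |
| beta | 4.00 | 61.2 | 38.7 |
| beta | 6.00 | 63.9 | 36.6 |
| beta | 10.0 | 66.6 | 32.9 |
| beta | 15.0 | 67.7 | 32.4 |
| beta | 25.0 | 67.7 | 31.6 |
| delta | 1.00 | 91.7 | 7.8 |
| delta | 1.33 | 93.8 | 5.6 |
| delta | 2.00 | 97.2 | 2.7 |
| delta | 3.00 | 98.5 | 1.8 |
| delta | 5.00 | 99.5 | 0.5 |
| delta | 8.00 | 98.8 | 0 |
| delta | 12.0 | 100.0 | 0.5 |
| gamma | 2.00 | 34.1 | 66.2 |
| gamma | 4.00 | 36.6 | 64.0 |
| gamma | 6.00 | 36.4 | 61.6 |
| gamma | 12.0 | 36.2 | 62.8 |
| gamma | 25.0 | 36.7 | 63.6 |

(standard deviation of a reading: 0.5 percentage points)

- which of the two ends with the higher amount of target, in percent of the starting material charged ("neither" if they lie within 2 percentage points) (east / north-east / neither)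
- target at the end, in percent of the starting material charged, east
- target at the end, in percent of the starting material charged, north-east

- every charge counts on the volume at the start, and the solution that is fed holds the whole dose
- a reading or a percentage of target counts all its forms, free or not

I count one quantity per flask. In east, 1.20 equiv of partner less 0.800 equiv of second substrate and 0.200 equiv of third substrate leaves 0.200. This difference is the spare partner S, what stays for target once each substrate molecule has taken one partner. Beta has S = 0.700 and ends at 67.7 %, so I read both substrates there as served ahead of starting material.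

North-east looks nearly the same as gamma: both hold 0.800 equiv of partner and receive third substrate over 3.0 h. Gamma has S = 0.310 but ends at 36.7 %, higher by 0.0570, and it already shows 34.1 % at 2.00 h, inside the feed. I read that gap as third substrate that came too late to find partner. North-east has S = 0.400, so adding gamma's gap I reckon about 45.7 %. North-east runs at 25 °C and gamma at 10 °C, and no earlier run shows that change by itself, so this figure is rough. East receives its third substrate at the start, so nothing arrives late and I reckon S itself, about 20.0 %. North-east should therefore end higher.

The forecast says east, with 68 % (56 % to 80 %) for east and 38 % (33 % to 43 %) for north-east, holding that “the third substrate seems to eat about 2 equiv of partner”.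

East gives 20.3 % and north-east 51.6 %, so north-east ends higher.

    starting material + partner → target (k = 0.370 M⁻¹ min⁻¹, Ea = 73.0 kJ mol⁻¹)
    third substrate + partner → third product (k = 5.30 M⁻¹ min⁻¹, Ea = 64.0 kJ mol⁻¹)
    partner + target ⇌ idle adduct, settled at all times (K = 8.20 M⁻¹, ΔH = 18.0 kJ mol⁻¹)
    second substrate + partner → second product (k = 11.0 M⁻¹ min⁻¹, Ea = 40.0 kJ mol⁻¹)
    partner → decomposed reagent (k = 0.00200 min⁻¹, Ea = 92.0 kJ mol⁻¹)
    (constants at 25 °C)

North-east lands above my reckoning and above its S of 0.400: at 3.00 h its partner stands at 0 % of its charge, with 66.0 % of the charged third substrate still unused. The flask like east but with 0.0800 equiv of third substrate has S = 0.320 and gives 31.0 %.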